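## Retrosynthetic overview

- **Feature.** In ring A, the ring oxygen O1 (on C8a) and the 6-hydroxyl are para, and the 7-methoxyl is the neighbour of C6. These three oxygens are those of 2-methoxy-1,4-benzoquinone, whose free carbon C5 corresponds to C4a.
- **Key disconnection C4–C4a.** Light-driven addition of the acyl radical of a ring B α-methoxycinnamaldehyde to that quinone re-aromatises ring A as the hydroquinone. It gives the whole C6–C3–C6 skeleton as a 2'-hydroxy-α-methoxychalcone.
- **Second disconnection O1–C2.** Ring C is the only ring that is built, and it is closed last by iodine/DMSO cyclodehydrogenation, after the non-chelated hydroxyl is masked as its acetate. Rings A and B are bought as six-membered carbocycles.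
- **The enal** comes from 2,4-dimethoxybenzaldehyde. Baeyer–Villiger oxidation puts oxygen on the ring, sulfonylation and Vilsmeier formylation give the 2,4,5-trioxygenated aldehyde, and a glycolate aldol/elimination, reduction and reoxidation add C3 and C4.
- **O5' travels as a benzenesulfonate, not as a benzyl ether.** Benzylic C–H bonds and a more electron-rich ring B would compete for the excited quinone. The sulfonate leaves together with the acetate in the last step.

Key step: step 9

Assumption: the target has no stereocentre. The only stereo-element met on the way is the geometry of the enol-ether alkene, drawn Z throughout; either isomer or a mixture serves, because step 11 erases it.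

## Route

Step 1
Reactants: 1 2,4-dimethoxybenzaldehyde
Product: 3 2,4-dimethoxyphenol, via 2,4-dimethoxyphenyl formate 2 (not isolated)
Conditions: mCPBA, CH2Cl2, 0 °C to rt; then K2CO3 (0.2 equiv), MeOH, rt
Reagents that add atoms: mCPBA (3-chloroperoxybenzoic acid), O=C(OO)c1cccc(Cl)c1
Why: Baeyer–Villiger (Dakin-type) oxidation, in which the electron-rich 2,4-dimethoxyphenyl group migrates in preference to hydrogen and the labile aryl formate 2 is then cleaved by base-catalysed methanolysis.

Step 2
Reactants: 3 2,4-dimethoxyphenol
Product: 4 2,4-dimethoxyphenyl benzenesulfonate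
Conditions: PhSO2Cl, Et3N, DMAP (cat.), CH2Cl2, 0 °C to rt
Reagents that add atoms: benzenesulfonyl chloride, O=S(=O)(Cl)c1ccccc1
Why: DMAP-catalysed O-sulfonylation of a phenol gives an aryl sulfonate that has no weak C–H bond and should withstand ester enolates, cold hydride, MnO2, visible light and hot DMSO.

Step 3
Reactants: 4 2,4-dimethoxyphenyl benzenesulfonate
Product: 6 5-formyl-2,4-dimethoxyphenyl benzenesulfonate, via aryl iminium chloride 5 (not isolated)
Conditions: POCl3, DMF, 0 to 80 °C; then ice-water
Reagents that add atoms: DMF, CN(C)C=O; water, O; POCl3, O=P(Cl)(Cl)Cl (chloride ion of 5 only)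
Why: Vilsmeier–Haack formylation, in which the two methoxy groups jointly activate C5 of 4 (para to one, ortho to the other), the site between them is too hindered for the bulky chloroiminium ion, and the meta sulfonate only slows the substitution, hence the heating.

Step 4
Reactants: 7 methyl methoxyacetate; 6 5-formyl-2,4-dimethoxyphenyl benzenesulfonate
Product: 9 methyl 3-[5-(benzenesulfonyloxy)-2,4-dimethoxyphenyl]-3-hydroxy-2-methoxypropanoate (racemic syn/anti mixture), via chelated lithium enolate 8 (not isolated)
Conditions: LiN(i-Pr)2, 7, THF, −78 °C; then 6, −78 °C; AcOH quench at −78 °C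
Reagents that add atoms: LiN(i-Pr)2, CC(C)[N-]C(C)C.[Li+] (lithium of 8 only)
Why: Aldol addition of a preformed glycolate ester enolate to a non-enolisable aldehyde, which at −78 °C should be much faster than attack at sulfonate sulfur; the two new stereocentres are left uncontrolled because step 5 destroys both.

Step 5
Reactants: 9 methyl 3-[5-(benzenesulfonyloxy)-2,4-dimethoxyphenyl]-3-hydroxy-2-methoxypropanoate
Product: 11 methyl (Z)-3-[5-(benzenesulfonyloxy)-2,4-dimethoxyphenyl]-2-methoxyprop-2-enoate, via benzylic mesylate 10 (not isolated)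
Conditions: MsCl, Et3N, CH2Cl2, 0 °C; then DBU, 0 °C to rt
Reagents that add atoms: methanesulfonyl chloride, CS(=O)(=O)Cl (mesyl group of 10 only)
Why: Mesylation followed by base-induced β-elimination of E1cB type lets both diastereomers converge and should favour the more stable Z alkene, with the aryl group trans to the ester.

Step 6
Reactants: 11 methyl (Z)-3-[5-(benzenesulfonyloxy)-2,4-dimethoxyphenyl]-2-methoxyprop-2-enoate
Product: 12 (Z)-3-[5-(benzenesulfonyloxy)-2,4-dimethoxyphenyl]-2-methoxyprop-2-en-1-ol
Conditions: i-Bu2AlH (2.3 equiv), CH2Cl2, −78 °C; aq. potassium sodium tartrate work-up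
Reagents that add atoms: none
Why: 1,2-Reduction of a conjugated ester to the allylic alcohol with i-Bu2AlH, cold enough to leave the aryl sulfonate alone, with a neutral work-up that spares the acid-sensitive enol ether.

Step 7
Reactants: 12 (Z)-3-[5-(benzenesulfonyloxy)-2,4-dimethoxyphenyl]-2-methoxyprop-2-en-1-ol
Product: 13 (Z)-3-[5-(benzenesulfonyloxy)-2,4-dimethoxyphenyl]-2-methoxyprop-2-enal
Conditions: MnO2 (activated, excess), CH2Cl2, rt
Reagents that add atoms: none
Why: Selective allylic alcohol oxidation on MnO2 runs under neutral conditions, stops at the aldehyde and keeps the enol ether and the sulfonate intact.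

Step 8
Reactants: 14 2-methoxyhydroquinone
Product: 15 2-methoxy-1,4-benzoquinone
Conditions: Ag2O, MgSO4, Et2O, rt, dark
Reagents that add atoms: none
Why: Two-electron hydroquinone-to-quinone oxidation with Ag2O is neutral and anhydrous, so that after filtration the light- and base-sensitive quinone can be used fresh.

Step 9
Reactants: 13 (Z)-3-[5-(benzenesulfonyloxy)-2,4-dimethoxyphenyl]-2-methoxyprop-2-enal; 15 2-methoxy-1,4-benzoquinone
Product: 16 (Z)-3-[5-(benzenesulfonyloxy)-2,4-dimethoxyphenyl]-1-(2,5-dihydroxy-4-methoxyphenyl)-2-methoxyprop-2-en-1-one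
Conditions: hν (455 nm LEDs), 15 (2 equiv, in two portions), PhCF3 (degassed), 20 °C, argon
Reagents that add atoms: none
Why: Light of 455 nm should be absorbed only by quinone 15, whose triplet state abstracts the formyl hydrogen of 13 and leaves a semiquinone and a σ-type α-methoxycinnamoyl radical that has no easy decarbonylation path, because a vinyl radical would result. This nucleophilic acyl radical bonds to C5 of a quinone molecule (free addition to ground-state 15 or collapse of the radical pair), and hydrogen return from the semiquinone followed by enolisation re-aromatises ring A, so the C4–C4a bond joins two carbons that are both electrophilic in polar terms, with complete atom economy. The closest known reaction is the photo-Friedel–Crafts acylation of 1,4-benzoquinones and 1,4-naphthoquinones with aldehydes, which is established for aliphatic, aromatic and α,β-unsaturated aldehydes. No ring is closed and no stereocentre is formed, and any E/Z scrambling of the alkene by energy transfer is harmless because step 11 erases the geometry. Regioselectivity for C5 over C6 and C3 is needed and rests on the methoxy group, which turns C2=C3–C4=O into a vinylogous ester and leaves C5, the β-carbon of the unperturbed C1 enone, as the most electrophilic site, the same one that polar nucleophiles choose. Chemoselectivity for formyl hydrogen abstraction over oxetane or cyclobutane formation, electron-transfer quenching and attack on other C–H bonds is helped by the captodative trisubstituted alkene, by the sulfonate (no benzylic C–H, a less donating ring B, an enal absorption that should end below the irradiation wavelength) and by 16 being a poorer reductant than 14, so that excess 15 should not oxidise it.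

Step 10
Reactants: 16 (Z)-3-[5-(benzenesulfonyloxy)-2,4-dimethoxyphenyl]-1-(2,5-dihydroxy-4-methoxyphenyl)-2-methoxyprop-2-en-1-one
Product: 17 (Z)-1-(5-acetoxy-2-hydroxy-4-methoxyphenyl)-3-[5-(benzenesulfonyloxy)-2,4-dimethoxyphenyl]-2-methoxyprop-2-en-1-one
Conditions: Ac2O (1.05 equiv), pyridine, CH2Cl2, 0 °C
Reagents that add atoms: acetic anhydride, CC(=O)OC(C)=O
Why: Chemoselective O-acetylation, because the 2-hydroxyl is tied up in a hydrogen bond to the ketone and reacts far more slowly than the free 5-hydroxyl, whose masking removes the hydroquinone that step 11 would otherwise oxidise.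

Step 11
Reactants: 17 (Z)-1-(5-acetoxy-2-hydroxy-4-methoxyphenyl)-3-[5-(benzenesulfonyloxy)-2,4-dimethoxyphenyl]-2-methoxyprop-2-en-1-one
Product: 19 6-acetoxy-5'-(benzenesulfonyloxy)-3,7,2',4'-tetramethoxyflavone, via 3-methoxyflavanone 18 (not isolated)
Conditions: I2 (0.15 equiv), DMSO, 125 °C
Reagents that add atoms: none
Why: Iodine/DMSO cyclodehydrogenation of a 2'-hydroxychalcone, in which 6-endo-trig oxa-Michael closure forms O1–C2 and ring C, iodination of the C3 enol and loss of HI install C2=C3, DMSO returns HI to I2, and both alkene isomers and both flavanone diastereomers converge.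

Step 12
Reactants: 19 6-acetoxy-5'-(benzenesulfonyloxy)-3,7,2',4'-tetramethoxyflavone
Product: 20 6,5'-dihydroxy-3,7,2',4'-tetramethoxyflavone
Conditions: KOH (2 M aq.), 1,4-dioxane, 60 °C, argon; then 1 M HCl to pH 3
Reagents that add atoms: none
Why: Saponification, in which hydroxide cleaves the aryl acetate at the acyl carbon and the aryl sulfonate at sulfur, the alcohol-free medium excludes an alkyl sulfonate that could alkylate the phenoxides, and the acidic work-up should reclose any ring C that has opened reversibly.

## Compound list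

1 | 2,4-dimethoxybenzaldehyde | COc1ccc(C=O)c(OC)c1 | starting material
2 | 2,4-dimethoxyphenyl formate (not isolated) | COc1ccc(OC=O)c(OC)c1 | intermediate
3 | 2,4-dimethoxyphenol | COc1ccc(O)c(OC)c1 | intermediate
4 | 2,4-dimethoxyphenyl benzenesulfonate | COc1ccc(OS(=O)(=O)c2ccccc2)c(OC)c1 | intermediate
5 | N-{[5-(benzenesulfonyloxy)-2,4-dimethoxyphenyl]methylidene}-N-methylmethanaminium chloride (not isolated) | C[N+](C)=Cc1cc(OS(=O)(=O)c2ccccc2)c(OC)cc1OC.[Cl-] | intermediate
6 | 5-formyl-2,4-dimethoxyphenyl benzenesulfonate | O=Cc1cc(OS(=O)(=O)c2ccccc2)c(OC)cc1OC | intermediate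
7 | methyl methoxyacetate | COCC(=O)OC | starting material
8 | lithium (E)-1,2-dimethoxyethen-1-olate, methoxy oxygen and O–Li cis (chelated; not isolated) | CO/C=C(\[O-])OC.[Li+] | intermediate
9 | methyl 3-[5-(benzenesulfonyloxy)-2,4-dimethoxyphenyl]-3-hydroxy-2-methoxypropanoate (racemic syn/anti mixture, no configuration assigned) | COC(=O)C(OC)C(O)c1cc(OS(=O)(=O)c2ccccc2)c(OC)cc1OC | intermediate
10 | methyl 3-[5-(benzenesulfonyloxy)-2,4-dimethoxyphenyl]-2-methoxy-3-(methanesulfonyloxy)propanoate (racemic diastereomer mixture; not isolated) | COC(=O)C(OC)C(OS(C)(=O)=O)c1cc(OS(=O)(=O)c2ccccc2)c(OC)cc1OC | intermediate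
11 | methyl (Z)-3-[5-(benzenesulfonyloxy)-2,4-dimethoxyphenyl]-2-methoxyprop-2-enoate | COC(=O)/C(OC)=C/c1cc(OS(=O)(=O)c2ccccc2)c(OC)cc1OC | intermediate
12 | (Z)-3-[5-(benzenesulfonyloxy)-2,4-dimethoxyphenyl]-2-methoxyprop-2-en-1-ol | OC/C(OC)=C/c1cc(OS(=O)(=O)c2ccccc2)c(OC)cc1OC | intermediate
13 | (Z)-3-[5-(benzenesulfonyloxy)-2,4-dimethoxyphenyl]-2-methoxyprop-2-enal | O=C/C(OC)=C/c1cc(OS(=O)(=O)c2ccccc2)c(OC)cc1OC | intermediate
14 | 2-methoxyhydroquinone | COc1cc(O)ccc1O | starting material
15 | 2-methoxy-1,4-benzoquinone | COC1=CC(=O)C=CC1=O | intermediate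
16 | (Z)-3-[5-(benzenesulfonyloxy)-2,4-dimethoxyphenyl]-1-(2,5-dihydroxy-4-methoxyphenyl)-2-methoxyprop-2-en-1-one | COc1cc(O)c(C(=O)/C(OC)=C/c2cc(OS(=O)(=O)c3ccccc3)c(OC)cc2OC)cc1O | intermediate
17 | (Z)-1-(5-acetoxy-2-hydroxy-4-methoxyphenyl)-3-[5-(benzenesulfonyloxy)-2,4-dimethoxyphenyl]-2-methoxyprop-2-en-1-one | COc1cc(O)c(C(=O)/C(OC)=C/c2cc(OS(=O)(=O)c3ccccc3)c(OC)cc2OC)cc1OC(C)=O | intermediate
18 | 6-acetoxy-5'-(benzenesulfonyloxy)-3,7,2',4'-tetramethoxyflavanone (racemic cis/trans mixture, no configuration assigned; not isolated) | COC1C(=O)c2cc(OC(C)=O)c(OC)cc2OC1c3cc(OS(=O)(=O)c4ccccc4)c(OC)cc3OC | intermediate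
19 | 6-acetoxy-5'-(benzenesulfonyloxy)-3,7,2',4'-tetramethoxyflavone | COc1cc(OC)c(-c2oc3cc(OC)c(OC(C)=O)cc3c(=O)c2OC)cc1OS(=O)(=O)c4ccccc4 | intermediate
20 | 6,5'-dihydroxy-3,7,2',4'-tetramethoxyflavone | COc1cc(OC)c(-c2oc3cc(OC)c(O)cc3c(=O)c2OC)cc1O | target

## Step count and risks

Total step count: 12.
Longest linear sequence: 11 steps (steps 1–7 and 9–12, from 2,4-dimethoxybenzaldehyde). Step 8 is the one-step side branch.

### Steps most likely to fail

**Step 9.**

- The quinone triplet may be deactivated without reaction, by energy or electron transfer to the styrene-type alkene and ring B.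
- Its methoxy group may lower its hydrogen-abstracting power.
- Cycloaddition across the enol-ether alkene, O-acylation of the semiquinone, or bonding at C6 may compete.

Fallback: the C4–C4a bond is made by polar aromatic substitution on the reduced ring A instead of radical addition to the quinone. Setting out from 14, a Hoesch acylation with methoxyacetonitrile (ZnCl2, dry HCl, Et2O, 0 °C) should attack the position para to the methoxy group and ortho to a hydroxyl. It should precipitate 1-(2,5-dihydroxy-4-methoxyphenyl)-2-methoxyethan-1-iminium chloride F1, which hot water hydrolyses to 1-(2,5-dihydroxy-4-methoxyphenyl)-2-methoxyethan-1-one F2. An acid-catalysed Claisen–Schmidt condensation of F2 with aldehyde 6 (dry HCl, EtOH, 0 °C to rt, argon) then forms the alkene and comes back to the route at 16.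

**Step 11.**

- Closure onto the hindered, fully substituted alkene may be slow.
- During that time the acetate could be lost, and the exposed hydroquinone oxidised.
- The electron-rich rings could also be iodinated.

Fallback: ring closure and dehydrogenation are separated. Setting out from 17, acid-catalysed oxa-Michael cyclisation (MeSO3H cat., AcOH, 80 °C) gives flavanone 18, this time isolated. Hydride abstraction from its benzylic, oxygen-bearing C2 with DDQ (1,4-dioxane, reflux) comes back to the route at 19.

**Step 12.**

- Hydroxide may add to C2 and open ring C, with retro-Claisen fission, at a rate comparable with the slow S–O cleavage.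
- The electron-rich phenoxides may be oxidised by traces of air.

Fallback: the sulfonate is exchanged for an acetate before the pyranone exists, so that the last step becomes a mild methanolysis.

- Setting out from 16, KOH (2 M aq.) in 1,4-dioxane at 50 °C under argon gives (Z)-1-(2,5-dihydroxy-4-methoxyphenyl)-3-(5-hydroxy-2,4-dimethoxyphenyl)-2-methoxyprop-2-en-1-one F3.
- Ac2O (2.1 equiv) and pyridine at 0 °C acetylate the two non-chelated hydroxyls to give (Z)-1-(5-acetoxy-2-hydroxy-4-methoxyphenyl)-3-(5-acetoxy-2,4-dimethoxyphenyl)-2-methoxyprop-2-en-1-one F4.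
- I2 (cat.) in DMSO at 125 °C leads through 6,5'-diacetoxy-3,7,2',4'-tetramethoxyflavanone F5 to 6,5'-diacetoxy-3,7,2',4'-tetramethoxyflavone F6.
- K2CO3 (cat.) in MeOH at rt under argon comes back to the route at 20.

## Further compounds

F1 | step 9 | 1-(2,5-dihydroxy-4-methoxyphenyl)-2-methoxyethan-1-iminium chloride | COCC(=[NH2+])c1cc(O)c(OC)cc1O.[Cl-]
F2 | step 9 | 1-(2,5-dihydroxy-4-methoxyphenyl)-2-methoxyethan-1-one | COCC(=O)c1cc(O)c(OC)cc1O
F0 | step 11 | none | none
F3 | step 12 | (Z)-1-(2,5-dihydroxy-4-methoxyphenyl)-3-(5-hydroxy-2,4-dimethoxyphenyl)-2-methoxyprop-2-en-1-one | COc1cc(O)c(C(=O)/C(OC)=C/c2cc(O)c(OC)cc2OC)cc1O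
F4 | step 12 | (Z)-1-(5-acetoxy-2-hydroxy-4-methoxyphenyl)-3-(5-acetoxy-2,4-dimethoxyphenyl)-2-methoxyprop-2-en-1-one | COc1cc(O)c(C(=O)/C(OC)=C/c2cc(OC(C)=O)c(OC)cc2OC)cc1OC(C)=O
F5 | step 12 | 6,5'-diacetoxy-3,7,2',4'-tetramethoxyflavanone (racemic cis/trans mixture) | COC1C(=O)c2cc(OC(C)=O)c(OC)cc2OC1c3cc(OC(C)=O)c(OC)cc3OC
F6 | step 12 | 6,5'-diacetoxy-3,7,2',4'-tetramethoxyflavone | COc1cc(OC)c(-c2oc3cc(OC)c(OC(C)=O)cc3c(=O)c2OC)cc1OC(C)=O
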